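Chroman numbering used throughout: O1, C2 (aryl-bearing), C3, C4 (chain-bearing), C4a, C5 (OH), C6, C7 (OMe), C8 (acyl), C8a; side chain C1''–C4'' with the carbinol at C2''. Compounds 1–25 are defined in the steps and collected in the list after step 16.

## Analysis of the target

The target is a 2-arylchroman (a flavan) whose ring A is substituted at every position but C6: hydroxyl at C5, methoxy at C7 and an (E)-4-hydroxycinnamoyl group (a chalcone) at C8. C4 carries a 2-hydroxy-4-(4-hydroxyphenyl)butyl chain, so C2–C3–C4–C1''–C4'' is a 1,7-diarylheptanoid fused to the chalcone ring A through C4–C4a and O1–C2. There are three stereocentres, C2 (R), C4 (S) and C2'' (R). C2 and C4 are trans on the pyran ring, with the aryl group equatorial and the chain pseudoaxial, away from the peri C5 oxygen. C4 and C2'' are 1,3-related across an open-chain CH2, so no ring relays configuration between them. The sensitive groups are the enone (it excludes hydrogenolysis and hydride at the end), four phenols and the O1–C2 bond. That bond is a para-hydroxybenzylic ether that ionises under acid or opens through a para-quinone methide under base, and the C2'' hydroxyl can then capture C2 to give an isomeric tetrahydropyran. The hard points are C4 beside a remote stereocentre, the regiochemistry on ring A (C5 hydroxyl against C7 methoxy, acyl at C8 and not C6) and a protecting-group plan that survives two organolithium steps. The strategy rests on one feature: O1–C8a–C4a–C4 is the heterodiene of an ortho-quinone methide of a 2-alkylated 5-methoxyresorcinol, and C2–C3 is the double bond of 4-hydroxystyrene.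

## Retrosynthetic reasoning

**25 to 24.** Only five O–Si bonds are cut. All hydroxyls are carried as silyl ethers because the finished molecule tolerates neither hydrogenolysis nor strong acid or base, and because silyl ethers do not direct metalation in the step before.

**24 to 19 and 22.** The C8–C(=O) bond is cut. C8 is the only ring A carbon flanked by two ether oxygens (the C7 methoxy and O1), so it can be lithiated (23) and acylated with the complete cinnamoyl unit 22 in one operation. Electrophilic acylation could not tell C8 from C6. The acyl group also cannot be placed before the pyran ring is built: it would make the two ring A hydroxyls unequal and require the chelated, less nucleophilic one to become O1, and the enone would not survive the earlier hydride and organolithium steps. The forward reaction must choose C8 over C6, so the C5 oxygen carries a bulky, non-coordinating triisopropylsilyl group.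

**19 to 18.** A protecting-group step only.

**18 to 13 and 16.** This is the key disconnection: C3–C4 and O1–C2 are cut together in a retro-hetero-Diels–Alder sense. It removes the ring, two skeletal bonds and two stereocentres at once and leaves an achiral styrene 16 and a benzylic alcohol 13 whose carbinol configuration is irrelevant. Forward, dehydration of 13 gives the quinone methide 17, a chiral acid must set C4, and the ring closure must set C2 trans to it.

**13 to 12 to 11 to 10.** The benzylic carbinol is revealed last, by hydride reduction of ketone 12. The aryl–carbon bond has to be made with acetal-protected phenols, and their removal needs acid. A 2,4,6-trioxygenated benzylic alcohol ionises under the same acid, and an ortho methoxymethyl ether can close onto the carbinol as a cyclic formal. At the ketone level nothing can ionise, so 10 is oxidised to 11, the phenols are freed to give 12, and the carbinol is regenerated under basic, cold conditions.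

**10 to 8 and 6.** The C4–C4a bond is cut. The carbon between the two acetal ethers of 8 is the most acidic ring position, and it is exactly the carbon that must lie between the future O1 and C5 oxygen and para to the methoxy group. The symmetry of 7 therefore fixes the ring A pattern, and lithiation (9) and addition to aldehyde 6 join the two halves.

**6 to 3.** The C1''–C2'' bond is made by asymmetric allylation of 3, and the terminal alkene of 4 and 5 is a masked aldehyde released by ozonolysis. This is the only stereocentre bought from a reagent; 3 comes from ester 1 by silylation (2) and partial reduction.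

**Side pieces.** 16 comes from 14 by acetate removal and silylation, 22 from 20 and 21 by olefination, and 8 from 7 by acetal protection.

## Alternatives that were turned down

**Alternative 1:** O1–C8a and C4–C4a are cut, so ring A arrives as an unsymmetrical dialkoxy aryne between an (R)-benzylic alkoxide and a cross-conjugated dienone. In the forward step a fluoride source releases the aryne, the alkoxide adds at the carbon that becomes C8a, and the aryl anion at C4a closes 6-exo onto the enone β-carbon to give the 2,4-trans flavan A1.
- For it: the step is convergent, the aryne polarisation fixes the ring A regiochemistry, and C2 comes from a real, separately made stereocentre. On absolute control of C2 it is stronger than the chosen route.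
- Against it: the aryl anion is short-lived and sits next to acidic α- and γ-hydrogens of the dienone, so protonation competes with the Michael closure. The alkoxide is δ to the carbonyl and can be lost by vinylogous elimination under the basic conditions. C4 is set only by a kinetic closure of unknown selectivity.
- After A1 the C2'' carbinol must still be made by enantioselective reduction, the alkene saturated, the benzyl ether removed beside a benzylic C2–O bond, and the distal acetal ethers exchanged because they would misdirect the C8 lithiation.
- Comparison: the chosen route fixes C2'' before the key step, sets C2 from C4 by conformation, and needs four steps after the ring closure.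

**Alternative 2:** Only O1–C2 is cut; an open 1,3-diarylpropane already carries C4, the chain and the C8 acetyl group. A high-potential quinone oxidant removes hydride from the CH2 para to the benzyloxy group and the ring A phenol adds to the cation, giving the 8-acetyl flavan A2.
- For it: the acyl carbon is on ring A before the ring closes, so no late lithiation is needed. On that point it is stronger than the chosen route. The trans preference at C2 is the same conformational one.
- Against it: C4 must be built as an isolated open-chain stereocentre next to a fully substituted arene and related to C2'' by separate asymmetric operations, which is long. The oxidant also meets the C4–H and an electron-rich phenol, and the nucleophile is the chelated, least nucleophilic phenol.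
- After A2 the chalcone must be made by base condensation of a hindered, twisted acetyl group while acetate and pivalate esters are present, and the benzyl ether must come off without touching the enone.
- Comparison: the chosen route creates C4 and C2 together in the ring-forming step and uses one class of protecting group at the end.

**Alternative 3:** C2–C3 and C4–C4a are cut through a temporary tetrahydropyran in which the C2'' oxygen is bonded to C2. A silyl triflate ionises an α-acetoxy ether, the oxocarbenium ion cyclises onto the terminal alkene, and an unprotected, threefold-symmetric triphenol captures the ring cation to give the all-cis tetrahydropyran A3.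
- For it: the sequence is short and strongly precedented, and it starts from the same kind of homoallylic alcohol as 4. C4 is set against C2'' by an all-equatorial chair, and that cis relationship is the one the target needs. On control of C4 this is the strongest of the four strategies, stronger than the catalyst control relied on here.
- Against it: the tetrahydropyran must then be turned into the chroman by moving C2 from the chain oxygen to a ring A oxygen. That is an acid equilibrium against a strain-free all-equatorial ring with no clear driving force.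
- After the switch ring A is still a symmetrical triphenol: methylation at C7 against C5 and acylation at C8 against C6 are both unresolved, on a molecule with free phenols and a labile benzylic ether.
- Comparison: the chosen route forms the pyran directly as the chroman and has the ring A oxygen pattern fixed from 7. It pays for this with a catalyst-controlled C4.

Key step: step 12

Assumption: the sense of induction of the chiral phosphoric acid on this alkyl-substituted quinone methide cannot be predicted with confidence; the enantiomer of the acid is chosen so that 18 is formed, once a first comparison of the two shows which is the matched partner of the (R)-configured chain.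

## Route

Step 1
Reactants: 1 methyl 3-(4-hydroxyphenyl)propanoate
Product: 2 methyl 3-[4-(tert-butyldimethylsilyloxy)phenyl]propanoate
Conditions: TBSCl, imidazole, DMF, rt
Reagents that add atoms: tert-butyldimethylsilyl chloride, CC(C)(C)[Si](C)(C)Cl
Why: Standard silylation of a phenol; the silyl ether removes the acidic proton and, unlike an acetal ether, will not direct lithiation onto this ring later.

Step 2
Reactants: 2 methyl 3-[4-(tert-butyldimethylsilyloxy)phenyl]propanoate
Product: 3 3-[4-(tert-butyldimethylsilyloxy)phenyl]propanal
Conditions: i-Bu2AlH (1.05 equiv), CH2Cl2, −78 °C; Rochelle salt work-up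
Reagents that add atoms: none
Why: Partial reduction of a methyl ester; the aluminium hemiacetal is stable at −78 °C and releases the aldehyde only on work-up.

Step 3
Reactants: 3 3-[4-(tert-butyldimethylsilyloxy)phenyl]propanal
Product: 4 (3R)-1-[4-(tert-butyldimethylsilyloxy)phenyl]hex-5-en-3-ol
Conditions: (S)-1,1'-bi-2-naphthol (10 mol%), Ti(OiPr)4 (10 mol%), 4 Å MS, allyltributylstannane, CH2Cl2, −20 °C
Reagents that add atoms: allyltributylstannane, C=CC[Sn](CCCC)(CCCC)CCCC
Why: Keck asymmetric allylation; the (S)-binaphthol titanium complex delivers allyl to the Si face of unbranched aldehydes, which for 3 is the (R)-carbinol, and this sets C2'' of the target.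

Step 4
Reactants: 4 (3R)-1-[4-(tert-butyldimethylsilyloxy)phenyl]hex-5-en-3-ol
Product: 5 (3R)-3-(tert-butyldimethylsilyloxy)-1-[4-(tert-butyldimethylsilyloxy)phenyl]hex-5-ene
Conditions: TBSCl, imidazole, DMF, rt
Reagents that add atoms: tert-butyldimethylsilyl chloride, CC(C)(C)[Si](C)(C)Cl
Why: Silylation of an unhindered secondary alcohol; the ether keeps this oxygen from eliminating or chelating in the aryllithium addition and, later, from competing for the C2 cation.

Step 5
Reactants: 5 (3R)-3-(tert-butyldimethylsilyloxy)-1-[4-(tert-butyldimethylsilyloxy)phenyl]hex-5-ene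
Product: 6 (3R)-3-(tert-butyldimethylsilyloxy)-5-[4-(tert-butyldimethylsilyloxy)phenyl]pentanal
Conditions: O3, CH2Cl2, −78 °C (indicator end point); then PPh3, −78 °C to rt
Reagents that add atoms: ozone, [O-][O+]=O
Why: Ozonolysis of a terminal alkene with reductive work-up; the alkene reacts far faster than the silyloxyarene, and the β-silyloxy aldehyde is used at once so that it cannot eliminate.

Step 6
Reactants: 7 5-methoxyresorcinol
Product: 8 1-methoxy-3,5-bis(methoxymethoxy)benzene
Conditions: MOMCl, i-Pr2NEt, CH2Cl2, 0 °C to rt
Reagents that add atoms: chloromethyl methyl ether, COCCl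
Why: O-alkylation of both phenols under mild base; the acetal ethers are the directing groups for the next step.

Step 7
Reactants: 8 1-methoxy-3,5-bis(methoxymethoxy)benzene; 6 (3R)-3-(tert-butyldimethylsilyloxy)-5-[4-(tert-butyldimethylsilyloxy)phenyl]pentanal
Product: 10 (1RS,3R)-1-[2,6-bis(methoxymethoxy)-4-methoxyphenyl]-3-(tert-butyldimethylsilyloxy)-5-[4-(tert-butyldimethylsilyloxy)phenyl]pentan-1-ol, via aryllithium 9 (not isolated)
Conditions: n-BuLi, THF, 0 °C; then 6, −78 °C; H2O
Reagents that add atoms: none
Why: Directed ortho-metalation; the carbon between the two acetal ethers is doubly chelated and is deprotonated in preference to those next to the methoxy group, and the aryllithium adds to the aldehyde at −78 °C faster than it enolises it. The new carbinol forms as both epimers, which is harmless because it is oxidised next.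

Step 8
Reactants: 10 (1RS,3R)-1-[2,6-bis(methoxymethoxy)-4-methoxyphenyl]-3-(tert-butyldimethylsilyloxy)-5-[4-(tert-butyldimethylsilyloxy)phenyl]pentan-1-ol
Product: 11 (3R)-1-[2,6-bis(methoxymethoxy)-4-methoxyphenyl]-3-(tert-butyldimethylsilyloxy)-5-[4-(tert-butyldimethylsilyloxy)phenyl]pentan-1-one
Conditions: Dess–Martin periodinane, NaHCO3, CH2Cl2, 0 °C to rt
Reagents that add atoms: none
Why: Dess–Martin oxidation of a hindered benzylic alcohol under buffered conditions; it takes the ionisable carbinol out of the molecule before the phenols are freed.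

Step 9
Reactants: 11 (3R)-1-[2,6-bis(methoxymethoxy)-4-methoxyphenyl]-3-(tert-butyldimethylsilyloxy)-5-[4-(tert-butyldimethylsilyloxy)phenyl]pentan-1-one
Product: 12 (3R)-3-(tert-butyldimethylsilyloxy)-5-[4-(tert-butyldimethylsilyloxy)phenyl]-1-(2,6-dihydroxy-4-methoxyphenyl)pentan-1-one
Conditions: ZnBr2, n-PrSH, CH2Cl2, 0 °C, short reaction time
Reagents that add atoms: none
Why: Lewis acid and thiol cleavage of methoxymethyl ethers, which is fast enough that alkyl and aryl tert-butyldimethylsilyl ethers should persist; the ortho carbonyl assists and the product is a stable, hydrogen-bonded 2,6-dihydroxyaryl ketone.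

Step 10
Reactants: 12 (3R)-3-(tert-butyldimethylsilyloxy)-5-[4-(tert-butyldimethylsilyloxy)phenyl]-1-(2,6-dihydroxy-4-methoxyphenyl)pentan-1-one
Product: 13 2-{(1RS,3R)-3-(tert-butyldimethylsilyloxy)-5-[4-(tert-butyldimethylsilyloxy)phenyl]-1-hydroxypentyl}-5-methoxybenzene-1,3-diol
Conditions: NaBH4, THF/MeOH, 0 °C; pH 7 buffer work-up; used promptly
Reagents that add atoms: none
Why: Borohydride reduction of an ortho-hydroxyaryl ketone, the usual entry to ortho-hydroxybenzylic alcohols (as in flavanone to flavan-4-ol reductions); it is run cold and worked up at neutral pH because the product is a latent quinone methide. Both carbinol epimers form and both serve.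

Step 11
Reactants: 14 4-acetoxystyrene
Product: 16 4-(tert-butyldimethylsilyloxy)styrene, via 4-vinylphenol 15 (not isolated)
Conditions: K2CO3 (cat.), MeOH, 0 °C; solvent exchange; then TBSCl, imidazole, CH2Cl2, rt
Reagents that add atoms: tert-butyldimethylsilyl chloride, CC(C)(C)[Si](C)(C)Cl
Why: Methanolysis of the aryl acetate followed by silylation of the polymerisation-prone vinylphenol without isolating it.

Step 12
Reactants: 13 2-{(1RS,3R)-3-(tert-butyldimethylsilyloxy)-5-[4-(tert-butyldimethylsilyloxy)phenyl]-1-hydroxypentyl}-5-methoxybenzene-1,3-diol; 16 4-(tert-butyldimethylsilyloxy)styrene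
Product: 18 (2R,4R)-4-{(2R)-2-(tert-butyldimethylsilyloxy)-4-[4-(tert-butyldimethylsilyloxy)phenyl]butyl}-2-[4-(tert-butyldimethylsilyloxy)phenyl]-7-methoxychroman-5-ol (2,4-trans; same spatial arrangement as in 25, the C4 descriptor reads R only while the C2'' oxygen bears silicon), via ortho-quinone methide 17 (not isolated)
Conditions: 3,3'-bis(2,4,6-triisopropylphenyl)-1,1'-binaphthyl-2,2'-diyl hydrogen phosphate (10 mol%, whichever enantiomer leads to the 4R chroman 18), 16 (3 equiv), 4 Å MS, toluene, −20 °C to rt
Reagents that add atoms: none
Why: The phosphoric acid protonates the benzylic hydroxyl of 13 and, with loss of water, gives the ortho-quinone methide 17, held to the chiral phosphate by hydrogen bonds through its carbonyl oxygen and the remaining phenol; the two phenols of 13 are equivalent, so either gives the same heterodiene. The CH2 terminus of 16 attacks the methide carbon (C3–C4) and the quinone methide oxygen closes on the developing para-silyloxybenzylic cation (O1–C2) in an asynchronous, inverse-demand hetero-Diels–Alder reaction; the closest known reaction type is the Brønsted-acid-catalysed [4+2] of ortho-hydroxybenzylic alcohols with styrenes, chiral phosphoric acid versions included. The pyran ring closes in the cycloaddition mode, a four-atom heterodiene and a two-carbon alkene through a six-membered transition state, which in the stepwise limit is a six-membered attack of phenol oxygen on a benzylic cation. C4 is set by the catalyst: the bound phosphate shields one face of the planar methide carbon and has to override the weak 1,3-bias of the silyloxy-bearing C2''. C2 is set by the substrate relative to C4: the ring closes, and can re-open under the acid, so that the aryl group is equatorial while the C4 chain is pseudoaxial to avoid the peri C5 hydroxyl, which is the 2,4-trans arrangement. Regiochemistry needs no control beyond polarity, because the phloroglucinol-type ring makes C4 the electrophilic end and the para-silyloxy group makes the CH2 of 16 the nucleophilic end. The selectivity the step needs is capture of 17 by the styrene faster than its tautomerisation to an alkenylphenol or its self-addition, which the excess of the electron-rich styrene and the low temperature should secure; the silyl ether on C2'' keeps that oxygen from competing for the C2 cation.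

Step 13
Reactants: 18 (2R,4R)-4-{(2R)-2-(tert-butyldimethylsilyloxy)-4-[4-(tert-butyldimethylsilyloxy)phenyl]butyl}-2-[4-(tert-butyldimethylsilyloxy)phenyl]-7-methoxychroman-5-ol
Product: 19 (2R,4R)-4-{(2R)-2-(tert-butyldimethylsilyloxy)-4-[4-(tert-butyldimethylsilyloxy)phenyl]butyl}-2-[4-(tert-butyldimethylsilyloxy)phenyl]-7-methoxy-5-(triisopropylsilyloxy)chroman
Conditions: TIPSOTf, 2,6-lutidine, CH2Cl2, 0 °C to rt
Reagents that add atoms: triisopropylsilyl trifluoromethanesulfonate, CC(C)[Si](OS(=O)(=O)C(F)(F)F)(C(C)C)C(C)C
Why: Silylation of a hindered phenol with a silyl triflate; the triisopropylsilyl group removes the last acidic proton, screens C6 and does not coordinate lithium.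

Step 14
Reactants: 20 4-(tert-butyldimethylsilyloxy)benzaldehyde; 21 diethyl {2-[methoxy(methyl)amino]-2-oxoethyl}phosphonate
Product: 22 (E)-3-[4-(tert-butyldimethylsilyloxy)phenyl]-N-methoxy-N-methylprop-2-enamide
Conditions: NaH, THF, 0 °C to rt
Reagents that add atoms: none
Why: Horner–Wadsworth–Emmons olefination of an aromatic aldehyde with a stabilised phosphonate, which gives the (E)-alkene.

Step 15
Reactants: 19 (2R,4R)-4-{(2R)-2-(tert-butyldimethylsilyloxy)-4-[4-(tert-butyldimethylsilyloxy)phenyl]butyl}-2-[4-(tert-butyldimethylsilyloxy)phenyl]-7-methoxy-5-(triisopropylsilyloxy)chroman; 22 (E)-3-[4-(tert-butyldimethylsilyloxy)phenyl]-N-methoxy-N-methylprop-2-enamide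
Product: 24 (E)-1-[(2R,4R)-4-{(2R)-2-(tert-butyldimethylsilyloxy)-4-[4-(tert-butyldimethylsilyloxy)phenyl]butyl}-2-[4-(tert-butyldimethylsilyloxy)phenyl]-7-methoxy-5-(triisopropylsilyloxy)chroman-8-yl]-3-[4-(tert-butyldimethylsilyloxy)phenyl]prop-2-en-1-one, via C8-aryllithium 23 (not isolated)
Conditions: n-BuLi, THF, 0 °C; then 22, −78 to 0 °C; H2O
Reagents that add atoms: none
Why: Directed ortho-metalation at C8, the only position between two coordinating ether oxygens (C6 lies between the methoxy and the bulky silyloxy group), then Weinreb amide acylation. The chelated tetrahedral adduct prevents over-addition and keeps the enone masked until work-up.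

Step 16
Reactants: 24 (E)-1-[(2R,4R)-4-{(2R)-2-(tert-butyldimethylsilyloxy)-4-[4-(tert-butyldimethylsilyloxy)phenyl]butyl}-2-[4-(tert-butyldimethylsilyloxy)phenyl]-7-methoxy-5-(triisopropylsilyloxy)chroman-8-yl]-3-[4-(tert-butyldimethylsilyloxy)phenyl]prop-2-en-1-one
Product: 25 (E)-1-[(2R,4S)-5-hydroxy-4-[(2R)-2-hydroxy-4-(4-hydroxyphenyl)butyl]-2-(4-hydroxyphenyl)-7-methoxychroman-8-yl]-3-(4-hydroxyphenyl)prop-2-en-1-one (CNP0102599.2)
Conditions: Bu4NF, AcOH (1:1, excess), THF, 0 °C to rt
Reagents that add atoms: none
Why: Fluoride cleavage of the four aryl silyl ethers and the secondary alkyl silyl ether; the acetic acid buffer keeps the phenoxide concentration low so that the O1–C2 bond is not opened, and no stereocentre is touched.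

## Compound list

1 | methyl 3-(4-hydroxyphenyl)propanoate | COC(=O)CCc1ccc(O)cc1 | starting material
2 | methyl 3-[4-(tert-butyldimethylsilyloxy)phenyl]propanoate | COC(=O)CCc1ccc(O[Si](C)(C)C(C)(C)C)cc1 | intermediate
3 | 3-[4-(tert-butyldimethylsilyloxy)phenyl]propanal | O=CCCc1ccc(O[Si](C)(C)C(C)(C)C)cc1 | intermediate
4 | (3R)-1-[4-(tert-butyldimethylsilyloxy)phenyl]hex-5-en-3-ol | C=CC[C@H](O)CCc1ccc(O[Si](C)(C)C(C)(C)C)cc1 | intermediate
5 | (3R)-3-(tert-butyldimethylsilyloxy)-1-[4-(tert-butyldimethylsilyloxy)phenyl]hex-5-ene | C=CC[C@H](O[Si](C)(C)C(C)(C)C)CCc1ccc(O[Si](C)(C)C(C)(C)C)cc1 | intermediate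
6 | (3R)-3-(tert-butyldimethylsilyloxy)-5-[4-(tert-butyldimethylsilyloxy)phenyl]pentanal | O=CC[C@H](O[Si](C)(C)C(C)(C)C)CCc1ccc(O[Si](C)(C)C(C)(C)C)cc1 | intermediate
7 | 5-methoxyresorcinol (5-methoxybenzene-1,3-diol) | COc1cc(O)cc(O)c1 | starting material
8 | 1-methoxy-3,5-bis(methoxymethoxy)benzene | COCOc1cc(OC)cc(OCOC)c1 | intermediate
9 | [2,6-bis(methoxymethoxy)-4-methoxyphenyl]lithium | COCOc1cc(OC)cc(OCOC)c1[Li] | intermediate
10 | (1RS,3R)-1-[2,6-bis(methoxymethoxy)-4-methoxyphenyl]-3-(tert-butyldimethylsilyloxy)-5-[4-(tert-butyldimethylsilyloxy)phenyl]pentan-1-ol | COCOc1cc(OC)cc(OCOC)c1C(O)C[C@H](O[Si](C)(C)C(C)(C)C)CCc1ccc(O[Si](C)(C)C(C)(C)C)cc1 | intermediate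
11 | (3R)-1-[2,6-bis(methoxymethoxy)-4-methoxyphenyl]-3-(tert-butyldimethylsilyloxy)-5-[4-(tert-butyldimethylsilyloxy)phenyl]pentan-1-one | COCOc1cc(OC)cc(OCOC)c1C(=O)C[C@H](O[Si](C)(C)C(C)(C)C)CCc1ccc(O[Si](C)(C)C(C)(C)C)cc1 | intermediate
12 | (3R)-3-(tert-butyldimethylsilyloxy)-5-[4-(tert-butyldimethylsilyloxy)phenyl]-1-(2,6-dihydroxy-4-methoxyphenyl)pentan-1-one | COc1cc(O)c(C(=O)C[C@H](O[Si](C)(C)C(C)(C)C)CCc2ccc(O[Si](C)(C)C(C)(C)C)cc2)c(O)c1 | intermediate
13 | 2-{(1RS,3R)-3-(tert-butyldimethylsilyloxy)-5-[4-(tert-butyldimethylsilyloxy)phenyl]-1-hydroxypentyl}-5-methoxybenzene-1,3-diol | COc1cc(O)c(C(O)C[C@H](O[Si](C)(C)C(C)(C)C)CCc2ccc(O[Si](C)(C)C(C)(C)C)cc2)c(O)c1 | intermediate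
14 | 4-acetoxystyrene | CC(=O)Oc1ccc(C=C)cc1 | starting material
15 | 4-vinylphenol | C=Cc1ccc(O)cc1 | intermediate
16 | 4-(tert-butyldimethylsilyloxy)styrene | C=Cc1ccc(O[Si](C)(C)C(C)(C)C)cc1 | intermediate
17 | 6-{(3R)-3-(tert-butyldimethylsilyloxy)-5-[4-(tert-butyldimethylsilyloxy)phenyl]pentylidene}-5-hydroxy-3-methoxycyclohexa-2,4-dien-1-one (ortho-quinone methide) | COC1=CC(=O)C(=CC[C@H](O[Si](C)(C)C(C)(C)C)CCc2ccc(O[Si](C)(C)C(C)(C)C)cc2)C(O)=C1 | intermediate
18 | (2R,4R)-4-{(2R)-2-(tert-butyldimethylsilyloxy)-4-[4-(tert-butyldimethylsilyloxy)phenyl]butyl}-2-[4-(tert-butyldimethylsilyloxy)phenyl]-7-methoxychroman-5-ol (2,4-trans) | COc1cc(O)c2c(c1)O[C@@H](c1ccc(O[Si](C)(C)C(C)(C)C)cc1)C[C@@H]2C[C@H](O[Si](C)(C)C(C)(C)C)CCc1ccc(O[Si](C)(C)C(C)(C)C)cc1 | intermediate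
19 | (2R,4R)-4-{(2R)-2-(tert-butyldimethylsilyloxy)-4-[4-(tert-butyldimethylsilyloxy)phenyl]butyl}-2-[4-(tert-butyldimethylsilyloxy)phenyl]-7-methoxy-5-(triisopropylsilyloxy)chroman | COc1cc(O[Si](C(C)C)(C(C)C)C(C)C)c2c(c1)O[C@@H](c1ccc(O[Si](C)(C)C(C)(C)C)cc1)C[C@@H]2C[C@H](O[Si](C)(C)C(C)(C)C)CCc1ccc(O[Si](C)(C)C(C)(C)C)cc1 | intermediate
20 | 4-(tert-butyldimethylsilyloxy)benzaldehyde | O=Cc1ccc(O[Si](C)(C)C(C)(C)C)cc1 | starting material
21 | diethyl {2-[methoxy(methyl)amino]-2-oxoethyl}phosphonate | CCOP(=O)(CC(=O)N(C)OC)OCC | starting material
22 | (E)-3-[4-(tert-butyldimethylsilyloxy)phenyl]-N-methoxy-N-methylprop-2-enamide | CON(C)C(=O)/C=C/c1ccc(O[Si](C)(C)C(C)(C)C)cc1 | intermediate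
23 | C8-lithio derivative of 19 | COc1cc(O[Si](C(C)C)(C(C)C)C(C)C)c2c(c1[Li])O[C@@H](c1ccc(O[Si](C)(C)C(C)(C)C)cc1)C[C@@H]2C[C@H](O[Si](C)(C)C(C)(C)C)CCc1ccc(O[Si](C)(C)C(C)(C)C)cc1 | intermediate
24 | (E)-1-[(2R,4R)-4-{(2R)-2-(tert-butyldimethylsilyloxy)-4-[4-(tert-butyldimethylsilyloxy)phenyl]butyl}-2-[4-(tert-butyldimethylsilyloxy)phenyl]-7-methoxy-5-(triisopropylsilyloxy)chroman-8-yl]-3-[4-(tert-butyldimethylsilyloxy)phenyl]prop-2-en-1-one | COc1cc(O[Si](C(C)C)(C(C)C)C(C)C)c2c(c1C(=O)/C=C/c1ccc(O[Si](C)(C)C(C)(C)C)cc1)O[C@@H](c1ccc(O[Si](C)(C)C(C)(C)C)cc1)C[C@@H]2C[C@H](O[Si](C)(C)C(C)(C)C)CCc1ccc(O[Si](C)(C)C(C)(C)C)cc1 | intermediate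
25 | (E)-1-[(2R,4S)-5-hydroxy-4-[(2R)-2-hydroxy-4-(4-hydroxyphenyl)butyl]-2-(4-hydroxyphenyl)-7-methoxychroman-8-yl]-3-(4-hydroxyphenyl)prop-2-en-1-one | COc1cc(O)c2c(c1C(=O)/C=C/c1ccc(O)cc1)O[C@@H](c1ccc(O)cc1)C[C@@H]2C[C@H](O)CCc1ccc(O)cc1 | target

## Step count and least certain steps

Total: 16 steps. Longest linear sequence: 13 steps (1–5, 7–10, 12, 13, 15, 16).

**Step 12 (key step).** The most likely failure is poor facial selectivity at C4, if catalyst and the C2'' centre are mismatched or if the alkyl-substituted quinone methide binds the phosphate loosely. The second is tautomerisation of the quinone methide to an alkenylphenol, or its self-addition, in competition with capture by the styrene. The fallback gives up catalyst control and relies on separation. It sets out from 13 and 16, which are combined under an achiral acid (diphenyl hydrogen phosphate, toluene, 0 °C to rt). Ring closure still makes each product 2,4-trans, so 18 is formed together with the C4-epimeric (2S,4S)-trans chroman F1. Because C2'' is fixed, the two are diastereomers and are separated by chromatography (if necessary after the silylation of step 13), and the route is rejoined at 18.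

**Step 10.** The risks are over-reduction (the borate of the product losing oxygen to a quinone methide that takes up a second hydride) and dehydration of 13 on work-up or on silica. The fallback avoids the ketone reduction altogether. It sets out from 10 and removes the acetal ethers without Brønsted acid: TMSOTf and 2,2'-bipyridyl in CH2Cl2 at 0 °C convert the aryl acetals and the carbinol into the tris(trimethylsilyl) ether F2, and brief methanolysis with K2CO3 at 0 °C frees both phenols and the carbinol, coming back to the route at 13.

**Step 15.** The hindered aryllithium 23 may act as a base on the N-methoxy amide (loss of the methoxy group as formaldehyde) or add in conjugate fashion, and metalation may be incomplete or stray to C6 or C2. The fallback replaces acyl transfer by addition and oxidation. It sets out from 22, which i-Bu2AlH at −78 °C reduces to (E)-3-[4-(tert-butyldimethylsilyloxy)phenyl]prop-2-enal F3. The lithiated 19 (23) adds 1,2 to this aldehyde to give the C8 allylic alcohol F4 as a mixture of carbinol epimers, and MnO2 in CH2Cl2 oxidises it to the enone, coming back at 24.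

**Step 16.** Once the 4'-phenoxide forms, the O1–C2 bond can open through a para-quinone methide, because O1 belongs to an ortho-acylphenol and is a good leaving group. The result would be epimerisation at C2 or recapture by the C2'' oxygen to give the isomeric tetrahydropyran. The fallback splits the deprotection into two non-basic operations. It sets out from 24: HF·pyridine with excess pyridine in THF first removes the secondary alkyl silyl group while the phenols stay masked, giving the C2'' alcohol F5. KHF2 in MeOH at rt then removes the aryl silyl ethers under near-neutral conditions, coming back at 25.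

## Further compounds

F1 | step 12 | (2S,4S)-4-{(2R)-2-(tert-butyldimethylsilyloxy)-4-[4-(tert-butyldimethylsilyloxy)phenyl]butyl}-2-[4-(tert-butyldimethylsilyloxy)phenyl]-7-methoxychroman-5-ol (C2,C4-epimeric trans chroman) | COc1cc(O)c2c(c1)O[C@H](c1ccc(O[Si](C)(C)C(C)(C)C)cc1)C[C@H]2C[C@H](O[Si](C)(C)C(C)(C)C)CCc1ccc(O[Si](C)(C)C(C)(C)C)cc1
F2 | step 10 | tris(trimethylsilyl) ether of 13 (both phenols and the benzylic carbinol silylated) | COc1cc(O[Si](C)(C)C)c(C(O[Si](C)(C)C)C[C@H](O[Si](C)(C)C(C)(C)C)CCc2ccc(O[Si](C)(C)C(C)(C)C)cc2)c(O[Si](C)(C)C)c1
F3 | step 15 | (E)-3-[4-(tert-butyldimethylsilyloxy)phenyl]prop-2-enal | O=C/C=C/c1ccc(O[Si](C)(C)C(C)(C)C)cc1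
F4 | step 15 | (E)-1-[(2R,4R)-4-{(2R)-2-(tert-butyldimethylsilyloxy)-4-[4-(tert-butyldimethylsilyloxy)phenyl]butyl}-2-[4-(tert-butyldimethylsilyloxy)phenyl]-7-methoxy-5-(triisopropylsilyloxy)chroman-8-yl]-3-[4-(tert-butyldimethylsilyloxy)phenyl]prop-2-en-1-ol (carbinol epimers) | COc1cc(O[Si](C(C)C)(C(C)C)C(C)C)c2c(c1C(O)/C=C/c1ccc(O[Si](C)(C)C(C)(C)C)cc1)O[C@@H](c1ccc(O[Si](C)(C)C(C)(C)C)cc1)C[C@@H]2C[C@H](O[Si](C)(C)C(C)(C)C)CCc1ccc(O[Si](C)(C)C(C)(C)C)cc1
F5 | step 16 | (E)-1-[(2R,4S)-4-{(2R)-2-hydroxy-4-[4-(tert-butyldimethylsilyloxy)phenyl]butyl}-2-[4-(tert-butyldimethylsilyloxy)phenyl]-7-methoxy-5-(triisopropylsilyloxy)chroman-8-yl]-3-[4-(tert-butyldimethylsilyloxy)phenyl]prop-2-en-1-one | COc1cc(O[Si](C(C)C)(C(C)C)C(C)C)c2c(c1C(=O)/C=C/c1ccc(O[Si](C)(C)C(C)(C)C)cc1)O[C@@H](c1ccc(O[Si](C)(C)C(C)(C)C)cc1)C[C@@H]2C[C@H](O)CCc1ccc(O[Si](C)(C)C(C)(C)C)cc1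
A1 | alternative 1 | 2,4-trans 5-benzyloxy-7-methoxy-2-[4-(methoxymethoxy)phenyl]chroman carrying an (E)-2-oxo-4-[4-(methoxymethoxy)phenyl]but-3-enyl chain at C4 | COc1cc(OCc3ccccc3)c2c(c1)O[C@@H](c1ccc(OCOC)cc1)C[C@@H]2CC(=O)/C=C/c1ccc(OCOC)cc1
A2 | alternative 2 | 2,4-trans 8-acetyl-2-(4-benzyloxyphenyl)-5-(tert-butyldimethylsilyloxy)-7-methoxychroman with the (R)-2-acetoxy-4-(4-pivaloyloxyphenyl)butyl chain at C4 | COc1cc(O[Si](C)(C)C(C)(C)C)c2c(c1C(C)=O)O[C@@H](c1ccc(OCc3ccccc3)cc1)C[C@@H]2C[C@H](OC(C)=O)CCc1ccc(OC(=O)C(C)(C)C)cc1
A3 | alternative 3 | all-cis 2-[4-(tert-butyldimethylsilyloxy)phenyl]-4-(2,4,6-trihydroxyphenyl)-6-{2-[4-(tert-butyldimethylsilyloxy)phenyl]ethyl}tetrahydropyran | O1[C@@H](c2ccc(O[Si](C)(C)C(C)(C)C)cc2)C[C@@H](c2c(O)cc(O)cc2O)C[C@H]1CCc1ccc(O[Si](C)(C)C(C)(C)C)cc1
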